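At early times, in the cedar flask, the target holds nearly all of the pair of target and isomer of the product A, so follow the fraction left to the target and not the share made.

common to all: starting material 1.5 M
- cedar: the very flask that is asked about, followed so far
- flask: time 15 d

- cedar (time / d: isomer of the product A / %, target / %): 0.500: 0.5, 14.7; 1.67: 2.3, 12.2; 3.00: 3.1, 11.1; 4.00: 4.6, 10.4; 6.00: 6.2, 9.7

(scatter of a reading: 0.5 percentage points)

- steps thought possible: target <-> isomer of the product A; starting material <-> target; target <-> isomer of the product B; starting material <-> dormant form; starting material <-> isomer of the product A

1. share of isomer of the product A in isomer of the product A plus target at 1.5 h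
2. share of isomer of the product A in isomer of the product A plus target at 15 d
3. which of isomer of the product A and target there is more of at 15 d

Take the last cedar reading, divide isomer of the product A by target, and divide that ratio by the time 6.00 d. This gives the pair clock, the daily growth of the ratio, 0.107 d⁻¹, itself a reading with scatter. The readings at 3.00 d and 4.00 d give 0.0931 d⁻¹ and 0.111 d⁻¹, so try a straight line through the start.

Now write the fraction left as one over one plus clock times time. My own reckoning leaves 99.3% at 1.5 h, a share of 0.664%. It leaves 38.5% at 15 d, a share of 61.5%, and since that fraction is less than half, isomer of the product A leads.

The forecast, made apart from this, gave 0.8% and 60% with isomer of the product A ahead, reasoning that “the target looks like a fast-formed kinetic product”.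

The flask gives 1.78% and 60.0%, with isomer of the product A ahead, at 13.2% against 8.75%.

    target ⇌ isomer of the product A (k = 0.00250 h⁻¹)
    starting material ⇌ target (K = 0.370, k = 0.0340 h⁻¹)
    target ⇌ isomer of the product B (K = 2.70, k = 0.00520 h⁻¹)
    starting material ⇌ dormant form (K = 1.60, k = 0.0560 h⁻¹)
    starting material ⇌ isomer of the product A (K = 2.60, k = 5.10 × 10⁻⁴ h⁻¹)

Hold the clock against this flask first: it left 99.3% at 1.5 h, where the flask leaves 98.2%, and 38.5% at 15 d, where the flask leaves 40.0%. Then carry it to the neighbouring flask, charged with 0.60 M of starting material and otherwise the same. Each step in the scheme has one species on each side, so keep the clock unchanged and again expect 38.5% left. That neighbouring flask leaves 40.0%, a share of 60.0%, with target at 8.75% of its charge and isomer of the product A at 13.2%.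

The runs come from a simulation for an exercise, noise included.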